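## Analysis of the target

Pervilleanone (19) is an isoflavanone: ring A and the pyranone ring C form a chroman-4-one, and the pentasubstituted ring B sits on C3. C3 is the only stereocentre (R). It is benzylic and alpha to the C4 ketone, so it epimerises through the enol with base and more slowly with acid, and no second centre exists that could steer or restore it. Ring B carries 2'-OH, 3'-OMe, 4'-OMe and a 1,1-dimethylallyl group at C5'; this quaternary benzylic carbon with its vinyl group rules out hydrogenation, strong protic acid and electrophilic halogen sources late in the route. The 2'-phenol lies within reach of the C4 carbonyl and can close to a hemiketal and dehydrate under forcing acid, and both phenols would quench an electrophilic intermediate if left free. The difficulty is therefore to make C3 enantioselectively as late as possible, under conditions that are neither basic nor strongly acidic, next to an ortho-substituted aryl group, and then to unmask two phenols without disturbing it. The plan rests on C2: it is a CH2 group bound only to O1 and C3, which is the constitution of the methyl carbon of a methoxy group on C8a of ring A. The O1–C2 bond can therefore be bought as an aryl methyl ether and the C2–C3 bond made last by functionalising one of its C–H bonds from a reactive centre at C3.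

## Retrosynthetic reasoning

**19 to 18.** The last operation must not touch C3. Cutting the two O–Si bonds leads back to bis-silyl ether 18 and leaves only a buffered fluoride desilylation for the end. Both phenols must be masked before that, because a free phenol would capture the carbene of the ring closure by O–H insertion. The mask on O2' has to be a silyl group: any O-alkyl group there would offer a C–H bond at the distance that gives a five-membered ring from C3.

**18 to 17.** The C2–C3 bond is cut, which opens ring C and turns C2 back into the methyl group of a methoxy substituent and C3 into a carbene carbon, stored as the diazo group of diazoketone 17. Cuts at C3–C4, C3–C1' or O1–C2 would all lead to enolate or phenoxide chemistry, in which C3 is formed or handled under base. The carbene insertion is neutral, closes the ring and creates the stereocentre in one event. The forward reaction has to insert into a primary, oxygen-activated C–H bond through a six-membered closure with control of the C3 face.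

**17 to 16.** The C=N2 unit is removed to the methylene group of deoxybenzoin 16. This CH2 is benzylic and alpha to the ketone, so a diazo transfer from a sulfonyl azide needs only an amidine base.

**16 to 15, then to 10 and 12.** The ketone is taken back to alcohol 15 and the C4–C4a bond is cut, giving arylacetaldehyde 10 and aryl bromide 12, which is lithiated to 13 and transmetallated to 14. This cut divides the molecule into two halves of similar size, each derived from a commercial arene, and the bromine of 12 already marks the carbon that becomes C4a between the methoxy group and the ring.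

**10 to 9 to 8.** The C3–C4 bond is cut as a one-carbon homologation: aldehyde 10 comes from enol ether 9, and 9 from benzaldehyde 8 by a Wittig reaction. The formyl carbon of 8 thus becomes C3 and the added carbon becomes C4.

**8 to 7 to 4.** After removal of the silyl group, the bond from C5' to the quaternary carbon of phenol 7 is cut. C5' is para to the phenol oxygen and both ortho positions are occupied, so the 1,1-dimethylallyl group can be delivered from oxygen by two consecutive [3,3] shifts through dienones 5 and 6. The double allylic inversion returns the tertiary terminus to the ring. This avoids any cross-coupling to a quaternary carbon and uses the substitution pattern of the ring as the regiocontrol.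

**4 to 3 to 1 and 2.** The alkene of ether 4 comes from alkyne 3 by semi-hydrogenation, and the O–C bond of 3 is cut to commercial salicylaldehyde 1 and tertiary propargyl chloride 2. The propargyl route is used because a tertiary allyl ether cannot be made by direct alkylation.

**12 to 11.** The silyl ether is cut to commercial bromophenol 11.

## Alternatives that were turned down

**Alternative 1:** Ring B is built rather than bought. The disconnection runs through ring B: four of its carbons and both methoxy groups come from a squaric acid diester, the other two from an alkyne on C3 of a preformed 3,4-trans chroman-4-ol silyl ether. In the forward direction the alkynyl hydroxycyclobutenone is heated. Four-electron ring opening gives an alkynyl vinylketene, which closes across the future C1'–C2' bond and ends as the quinone A1, 2,3-dimethoxy-5-[(3,4-trans)-4-(triethylsilyloxy)-7-(triisopropylsilyloxy)chroman-3-yl]-1,4-benzoquinone.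
- For: the oxygen pattern of ring B is laid down with full regiocontrol. C3 travels next to a protected alcohol and not a ketone, so its configuration is safe until a final oxidation. On this point A1 is stronger than the chosen route, whose C3 centre is enolisable from the moment it exists.
- Against: the quinone carbonyl para to C2' ends up on C5', the carbon that must carry the 1,1-dimethylallyl group. After reduction the two hydroquinone oxygens must be told apart and the C5' oxygen replaced by a quaternary carbon in a crowded coupling. The chroman alkyne needs two stereocentres, one of which is later destroyed, and the sequence is several steps longer on both sides of its key step.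
- In its place the chosen route takes ring B with all its oxygens from a commercial benzaldehyde, needs no oxygen-to-carbon exchange, and spends its one stereocontrolling event on closing ring C.

**Alternative 2:** The cut is C3–C4. Ring A is a salicylaldehyde whose phenol oxygen is already linked through C2 to a benzylic carbon of ring B that bears a sulfonyl leaving group and an ortho phenol. Base expels sulfinate to give an ortho-quinone methide of ring B, an N-heterocyclic carbene converts the aldehyde into its Breslow intermediate, and this acyl anion equivalent adds to the exocyclic carbon. Ring C closes, ring B re-aromatises with the 2'-phenol free, and a chiral carbene sets C3, giving A2, (3R)-7-O-(triisopropylsilyl)pervilleanone.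
- For: acyl anion additions to quinone methides are established, no metal is needed, and A2 has only one silyl group left to remove. On protecting-group economy it is stronger than the chosen route.
- Against: the ring closure needs base, and the product has an acidic benzylic alpha-hydrogen, so C3 is exposed to racemising conditions while the reaction runs. A quinone methide on a ring with two methoxy donors is a weak acceptor and its exocyclic carbon is substituted. The sulfone precursor with its O1–C2–C3 chain takes more steps from the same ring B aldehyde than deoxybenzoin 16.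
- In its place the chosen route closes the ring in a neutral medium in which the new centre never meets base.

**Alternative 3:** C3 is inserted as a single carbon between C2 and C4 of a smaller ring. Ring A arrives as the silyl enol ether of a benzofuran-3-one and ring B as an aryl chlorodiazirine. The arylchlorocarbene cyclopropanates the enol ether double bond and the chlorocyclopropane opens with loss of chloride and the silyl group, so C2–C3 and C3–C4 form together and the furan ring grows into the pyranone ring of A3, 7-(triisopropylsilyloxy)-2'-(tert-butyldimethylsilyloxy)-3',4'-dimethoxy-5'-(2-methylbut-3-en-2-yl)isoflavone.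
- For: two bonds in one step, a very convergent union of two simple halves, and a flat, robust intermediate. In convergence it is as good as or better than the chosen route.
- Against: A3 has no stereocentre, so an enantioselective reduction of the C2–C3 double bond must follow, in practice reduction to the isoflavanol and re-oxidation, and the labile C3 then has to survive two more operations. A free chlorocarbene is generated in the presence of the terminal alkene of the 1,1-dimethylallyl group. The oxidative amidine-to-diazirine conversion must be run on an electron-rich arene carrying that alkene.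
- In its place the chosen route creates C3 with its configuration in the ring-closing step and reaches the natural product one step later.

Key step: step 11

Remark on the chemistry (assumption): Rh2(S-PTTL)4 is dirhodium tetrakis[N-phthaloyl-(S)-tert-leucinate]. Its sense of induction on this substrate cannot be derived with confidence, so it is assumed to give the 3R product; if the opposite face is preferred, the mirror-image catalyst Rh2(R-PTTL)4 is used under the same conditions.

## Route

Step 1
Reactants: 1 2-hydroxy-3,4-dimethoxybenzaldehyde; 2 3-chloro-3-methylbut-1-yne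
Product: 3 3,4-dimethoxy-2-[(2-methylbut-3-yn-2-yl)oxy]benzaldehyde
Conditions: CuCl2·2H2O (1 mol%), DBU, MeCN, 0 °C to rt
Reagents that add atoms: none
Why: Copper-catalysed propargylic etherification: DBU frees the hydrogen-bonded phenoxide and the copper acetylide of 2 ionises to an allenylidene-type electrophile that is attacked at the tertiary carbon, the standard entry to aryl 1,1-dimethylpropargyl ethers; the aldehyde is inert at this temperature.

Step 2
Reactants: 3 3,4-dimethoxy-2-[(2-methylbut-3-yn-2-yl)oxy]benzaldehyde
Product: 4 3,4-dimethoxy-2-[(2-methylbut-3-en-2-yl)oxy]benzaldehyde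
Conditions: H2 (1 atm), 5% Pd/CaCO3 poisoned with Pb(OAc)2, quinoline, EtOAc, rt
Reagents that add atoms: none
Why: Semi-hydrogenation over lead-poisoned palladium with quinoline should stop at the alkene and leave the aldehyde and the tertiary aryl ether untouched.

Step 3
Reactants: 4 3,4-dimethoxy-2-[(2-methylbut-3-en-2-yl)oxy]benzaldehyde
Product: 7 2-hydroxy-3,4-dimethoxy-5-(2-methylbut-3-en-2-yl)benzaldehyde, via ortho-dienone 5 (not isolated), via para-dienone 6 (not isolated)
Conditions: PhNEt2, 170 °C, argon
Reagents that add atoms: none
Why: Aromatic Claisen rearrangement followed by a Cope rearrangement (para-Claisen): both ortho carbons of 4 are substituted, so the first [3,3] shift gives a dienone that cannot enolise (shown as 5 with the allyl group on the methoxy-bearing carbon; arrival at the formyl-bearing carbon leads on in the same way), a second [3,3] shift moves the allyl group to the free C5 as in 6, and tautomerisation gives 7. Two allylic inversions in a row return the tertiary terminus to the ring, which places the 1,1-dimethylallyl group para to the phenol; because it does not end ortho to the phenol, no chroman or coumaran can form.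

Step 4
Reactants: 7 2-hydroxy-3,4-dimethoxy-5-(2-methylbut-3-en-2-yl)benzaldehyde
Product: 8 2-(tert-butyldimethylsilyloxy)-3,4-dimethoxy-5-(2-methylbut-3-en-2-yl)benzaldehyde
Conditions: TBSCl, imidazole, DMF, rt
Reagents that add atoms: tert-butyldimethylsilyl chloride, CC(C)(C)[Si](C)(C)Cl
Why: Standard silylation of a phenol; the silyl group puts silicon and not a C–H bond on O2', which matters in step 11, and keeps the 2'-phenol away from the later C4 carbonyl.

Step 5
Reactants: 8 2-(tert-butyldimethylsilyloxy)-3,4-dimethoxy-5-(2-methylbut-3-en-2-yl)benzaldehyde
Product: 9 1-(2-methoxyethenyl)-2-(tert-butyldimethylsilyloxy)-3,4-dimethoxy-5-(2-methylbut-3-en-2-yl)benzene (E/Z mixture)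
Conditions: [Ph3PCH2OMe]Cl, NaHMDS, THF, 0 °C to rt
Reagents that add atoms: (methoxymethyl)triphenylphosphonium chloride, COC[P+](c1ccccc1)(c1ccccc1)c1ccccc1.[Cl-]
Why: Wittig methoxymethylenation; the sodium base keeps lithium salts out, so the oxaphosphetane should collapse without a free benzylic alkoxide that could pull the silyl group off O2'. The alkene geometry of 9 is irrelevant.

Step 6
Reactants: 9 1-(2-methoxyethenyl)-2-(tert-butyldimethylsilyloxy)-3,4-dimethoxy-5-(2-methylbut-3-en-2-yl)benzene
Product: 10 2-[2-(tert-butyldimethylsilyloxy)-3,4-dimethoxy-5-(2-methylbut-3-en-2-yl)phenyl]acetaldehyde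
Conditions: 1 M aq. HCl, THF, 40 °C
Reagents that add atoms: water, O
Why: Acid hydrolysis of the enol ether: protonation at the benzylic carbon, addition of water to the oxocarbenium ion and loss of methanol give the arylacetaldehyde. The hindered aryl silyl ether and the monosubstituted alkene should tolerate dilute acid, and 10 is used at once because arylacetaldehydes self-condense on storage.

Step 7
Reactants: 11 4-bromo-3-methoxyphenol
Product: 12 (4-bromo-3-methoxyphenoxy)(tert-butyl)dimethylsilane
Conditions: TBSCl, imidazole, DMF, rt
Reagents that add atoms: tert-butyldimethylsilyl chloride, CC(C)(C)[Si](C)(C)Cl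
Why: Silylation of the ring A phenol so that it survives the organometallic step and cannot quench the carbene later.

Step 8
Reactants: 12 (4-bromo-3-methoxyphenoxy)(tert-butyl)dimethylsilane; 10 2-[2-(tert-butyldimethylsilyloxy)-3,4-dimethoxy-5-(2-methylbut-3-en-2-yl)phenyl]acetaldehyde
Product: 15 1-[4-(tert-butyldimethylsilyloxy)-2-methoxyphenyl]-2-[2-(tert-butyldimethylsilyloxy)-3,4-dimethoxy-5-(2-methylbut-3-en-2-yl)phenyl]ethanol (racemic), via aryllithium 13 (not isolated), via arylcerium dichloride 14 (not isolated)
Conditions: n-BuLi, THF, −78 °C; anhydrous CeCl3, −78 °C; then 10, −78 °C; aq. NH4Cl at −78 °C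
Reagents that add atoms: none
Why: Bromine–lithium exchange gives 13 at the carbon that becomes C4a, and transmetallation to the weakly basic organocerium reagent 14 should favour 1,2-addition over deprotonation of the enolisable arylacetaldehyde. The carbinol centre of 15 forms as a racemate and is erased in step 9.

Step 9
Reactants: 15 1-[4-(tert-butyldimethylsilyloxy)-2-methoxyphenyl]-2-[2-(tert-butyldimethylsilyloxy)-3,4-dimethoxy-5-(2-methylbut-3-en-2-yl)phenyl]ethanol
Product: 16 1-[4-(tert-butyldimethylsilyloxy)-2-methoxyphenyl]-2-[2-(tert-butyldimethylsilyloxy)-3,4-dimethoxy-5-(2-methylbut-3-en-2-yl)phenyl]ethanone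
Conditions: Dess–Martin periodinane, NaHCO3, CH2Cl2, 0 °C to rt
Reagents that add atoms: none
Why: Dess–Martin oxidation of the secondary benzylic alcohol under buffered, non-basic conditions should give the deoxybenzoin without touching the silyl ethers or the alkene.

Step 10
Reactants: 16 1-[4-(tert-butyldimethylsilyloxy)-2-methoxyphenyl]-2-[2-(tert-butyldimethylsilyloxy)-3,4-dimethoxy-5-(2-methylbut-3-en-2-yl)phenyl]ethanone
Product: 17 2-diazo-1-[4-(tert-butyldimethylsilyloxy)-2-methoxyphenyl]-2-[2-(tert-butyldimethylsilyloxy)-3,4-dimethoxy-5-(2-methylbut-3-en-2-yl)phenyl]ethanone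
Conditions: 4-acetamidobenzenesulfonyl azide, DBU, MeCN, 0 °C to rt
Reagents that add atoms: 4-acetamidobenzenesulfonyl azide, CC(=O)Nc1ccc(cc1)S(=O)(=O)N=[N+]=[N-]
Why: Regitz diazo transfer: the methylene of 16 is benzylic and alpha to the ketone, acidic enough for DBU, and its enolate attacks the terminal nitrogen of the sulfonyl azide; loss of the sulfonamide leaves the diazo group on the future C3.

Step 11
Reactants: 17 2-diazo-1-[4-(tert-butyldimethylsilyloxy)-2-methoxyphenyl]-2-[2-(tert-butyldimethylsilyloxy)-3,4-dimethoxy-5-(2-methylbut-3-en-2-yl)phenyl]ethanone
Product: 18 (3R)-7,2'-bis-O-(tert-butyldimethylsilyl)pervilleanone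
Conditions: Rh2(S-PTTL)4 (1 mol%), CH2Cl2, 4 Å MS, 0 °C, slow addition of 17 at high dilution
Reagents that add atoms: none
Why: Proposed new method: loss of N2 from 17 on the dirhodium carboxylate gives a rhodium-bound carbene at C3, stabilised by ring B as donor and the aroyl group as acceptor; the C–H bonds of the ortho methoxy group on ring A are hydridic because of the adjacent oxygen and stand in a 1,6-relationship to the carbene carbon, so a three-centre transition state (hydride shift to C3 concerted with C2–C3 bond formation) should release the catalyst and 18. The closest known reaction types are the dirhodium-catalysed insertion of 2-alkoxyaryl diazomethyl ketones into the O–CH2 bond to give chroman-4-ones, the C–H insertion cyclisation of α-aryl-α-diazo ketones, and the intermolecular insertion of aryl-substituted carbenes into the C–H bonds of methyl ethers; new is their combination, a six-ring insertion of a diaryl diazoketone into a primary O-methyl C–H bond with enantiocontrol. Ring C closes as a six-membered ring by 1,6-insertion, with the C4 carbonyl inside the new ring and the former methyl carbon becoming C2. C3 is the carbene carbon itself, and its configuration is fixed when the C–C bond forms inside the chiral pocket of the four N-phthaloyl-tert-leucinate ligands, which shield one face of the carbene. Three selectivities are needed: insertion must beat capture of the carbene by the methoxy oxygen (the five-membered oxonium ylide can go on only by a 1,2-shift of methyl, a poor migrating group, so its formation should be reversible and unproductive); the site must be the ring A methoxy group (the silyl group on O2' puts silicon, not a C–H bond, where a five-membered ring would form, and the 3'-methoxy and vinyl groups are out of reach); and carbene dimerisation and intermolecular cyclopropanation of the terminal alkene must be held back, which slow addition at high dilution should do. The medium is neutral, so the new enolisable centre is not exposed to base.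

Step 12
Reactants: 18 (3R)-7,2'-bis-O-(tert-butyldimethylsilyl)pervilleanone
Product: 19 pervilleanone, (3R)-7,2'-dihydroxy-3',4'-dimethoxy-5'-(2-methylbut-3-en-2-yl)isoflavanone
Conditions: HF·pyridine, pyridine, THF, 0 °C to rt; pH 7 buffer work-up
Reagents that add atoms: none
Why: Fluoride-induced cleavage of both aryl silyl ethers in a buffered, weakly acidic medium; no base is present, so the enolisable C3 centre should keep its configuration, and the acidity is too low for cyclodehydration of the 2'-phenol onto C4 or protonation of the alkene.

## Compound list

1 | 2-hydroxy-3,4-dimethoxybenzaldehyde | COc1ccc(C=O)c(O)c1OC | starting material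
2 | 3-chloro-3-methylbut-1-yne | C#CC(C)(C)Cl | starting material
3 | 3,4-dimethoxy-2-[(2-methylbut-3-yn-2-yl)oxy]benzaldehyde | C#CC(C)(C)Oc1c(C=O)ccc(OC)c1OC | intermediate
4 | 3,4-dimethoxy-2-[(2-methylbut-3-en-2-yl)oxy]benzaldehyde | C=CC(C)(C)Oc1c(C=O)ccc(OC)c1OC | intermediate
5 | 4,5-dimethoxy-5-(3-methylbut-2-en-1-yl)-6-oxocyclohexa-1,3-diene-1-carbaldehyde (ortho-dienone, racemic, not isolated) | O=CC1=CC=C(OC)C(OC)(CC=C(C)C)C1=O | intermediate
6 | 4,5-dimethoxy-3-(2-methylbut-3-en-2-yl)-6-oxocyclohexa-1,4-diene-1-carbaldehyde (para-dienone, racemic, not isolated) | O=CC1=CC(C(C)(C)C=C)C(OC)=C(OC)C1=O | intermediate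
7 | 2-hydroxy-3,4-dimethoxy-5-(2-methylbut-3-en-2-yl)benzaldehyde | C=CC(C)(C)c1cc(C=O)c(O)c(OC)c1OC | intermediate
8 | 2-(tert-butyldimethylsilyloxy)-3,4-dimethoxy-5-(2-methylbut-3-en-2-yl)benzaldehyde | C=CC(C)(C)c1cc(C=O)c(O[Si](C)(C)C(C)(C)C)c(OC)c1OC | intermediate
9 | 1-(2-methoxyethenyl)-2-(tert-butyldimethylsilyloxy)-3,4-dimethoxy-5-(2-methylbut-3-en-2-yl)benzene (E/Z mixture) | C=CC(C)(C)c1cc(C=COC)c(O[Si](C)(C)C(C)(C)C)c(OC)c1OC | intermediate
10 | 2-[2-(tert-butyldimethylsilyloxy)-3,4-dimethoxy-5-(2-methylbut-3-en-2-yl)phenyl]acetaldehyde | C=CC(C)(C)c1cc(CC=O)c(O[Si](C)(C)C(C)(C)C)c(OC)c1OC | intermediate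
11 | 4-bromo-3-methoxyphenol | COc1cc(O)ccc1Br | starting material
12 | (4-bromo-3-methoxyphenoxy)(tert-butyl)dimethylsilane | COc1cc(O[Si](C)(C)C(C)(C)C)ccc1Br | intermediate
13 | [4-(tert-butyldimethylsilyloxy)-2-methoxyphenyl]lithium (not isolated) | COc1cc(O[Si](C)(C)C(C)(C)C)ccc1[Li] | intermediate
14 | dichloro[4-(tert-butyldimethylsilyloxy)-2-methoxyphenyl]cerium (not isolated) | COc1cc(O[Si](C)(C)C(C)(C)C)ccc1[Ce](Cl)Cl | intermediate
15 | 1-[4-(tert-butyldimethylsilyloxy)-2-methoxyphenyl]-2-[2-(tert-butyldimethylsilyloxy)-3,4-dimethoxy-5-(2-methylbut-3-en-2-yl)phenyl]ethanol (racemic) | C=CC(C)(C)c1cc(CC(O)c2ccc(O[Si](C)(C)C(C)(C)C)cc2OC)c(O[Si](C)(C)C(C)(C)C)c(OC)c1OC | intermediate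
16 | 1-[4-(tert-butyldimethylsilyloxy)-2-methoxyphenyl]-2-[2-(tert-butyldimethylsilyloxy)-3,4-dimethoxy-5-(2-methylbut-3-en-2-yl)phenyl]ethanone | C=CC(C)(C)c1cc(CC(=O)c2ccc(O[Si](C)(C)C(C)(C)C)cc2OC)c(O[Si](C)(C)C(C)(C)C)c(OC)c1OC | intermediate
17 | 2-diazo-1-[4-(tert-butyldimethylsilyloxy)-2-methoxyphenyl]-2-[2-(tert-butyldimethylsilyloxy)-3,4-dimethoxy-5-(2-methylbut-3-en-2-yl)phenyl]ethanone | C=CC(C)(C)c1cc(C(=[N+]=[N-])C(=O)c2ccc(O[Si](C)(C)C(C)(C)C)cc2OC)c(O[Si](C)(C)C(C)(C)C)c(OC)c1OC | intermediate
18 | (3R)-7,2'-bis-O-(tert-butyldimethylsilyl)pervilleanone | C=CC(C)(C)c1cc([C@@H]2COc3cc(O[Si](C)(C)C(C)(C)C)ccc3C2=O)c(O[Si](C)(C)C(C)(C)C)c(OC)c1OC | intermediate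
19 | pervilleanone, (3R)-7,2'-dihydroxy-3',4'-dimethoxy-5'-(2-methylbut-3-en-2-yl)isoflavanone | C=CC(C)(C)c1cc([C@@H]2COc3cc(O)ccc3C2=O)c(O)c(OC)c1OC | target

## Step count and least certain steps

Total: 12 steps. Longest linear sequence: 11 steps (1 to 19 through steps 1–6 and 8–12); step 7 is a one-step side branch.

**Step 11 (key step, proposed new method).**
- Most likely failures: capture of the carbene by the methoxy oxygen followed by methyl migration and ring contraction; carbene dimerisation, because a primary C–H bond is a slow partner; poor facial selectivity, because the ortho silyloxy group twists ring B out of conjugation with the carbene carbon.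
- Fallback with known chemistry, from 16 back to 18: selective cleavage of the ring A methyl ether ortho to the ketone with BCl3 (CH2Cl2, −78 to 0 °C, chelation control) should give 1-[4-(tert-butyldimethylsilyloxy)-2-hydroxyphenyl]-2-[2-(tert-butyldimethylsilyloxy)-3,4-dimethoxy-5-(2-methylbut-3-en-2-yl)phenyl]ethanone F1. Condensation with N,N-dimethylformamide dimethyl acetal (toluene, 90 °C) closes ring C to 7,2'-bis(tert-butyldimethylsilyloxy)-3',4'-dimethoxy-5'-(2-methylbut-3-en-2-yl)isoflavone F2. Asymmetric transfer hydrogenation with RuCl(p-cymene)[(R,R)-TsDPEN] and HCO2H/Et3N reduces the C2–C3 double bond and then the ketone with dynamic kinetic resolution of the enolisable C3 centre; by analogy with aryl ketone reductions this should give (3R,4R)-cis-7,2'-bis(tert-butyldimethylsilyloxy)-3',4'-dimethoxy-5'-(2-methylbut-3-en-2-yl)isoflavan-4-ol F3. Dess–Martin oxidation as in step 9 returns the ketone without touching C3 and gives 18.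

**Step 3.**
- Most likely failures: heterolysis of the tertiary allyl ether with loss of isoprene, favoured because the salicylaldehyde phenoxide is a good leaving group; loss of the formyl group when the allyl group arrives at the formyl-bearing ortho carbon; a stalled second shift, because it forms a crowded aryl–quaternary carbon bond.
- Fallback, from 1 back to 9: bromination para to the phenol with NBS (MeCN, 0 °C) should give 5-bromo-2-hydroxy-3,4-dimethoxybenzaldehyde F4. Silylation as in step 4 gives 5-bromo-2-(tert-butyldimethylsilyloxy)-3,4-dimethoxybenzaldehyde F5, and methoxymethylenation as in step 5 gives 1-bromo-4-(tert-butyldimethylsilyloxy)-2,3-dimethoxy-5-(2-methoxyethenyl)benzene F6. A ligand-controlled, γ-selective Suzuki–Miyaura coupling with 3-methylbut-2-en-1-ylboronic acid pinacol ester (Pd(OAc)2, dialkylbiarylphosphine, K3PO4, THF/H2O) then joins the tertiary allyl terminus to the ring and gives 9. The quaternary centre is made by cross-coupling in place of the sigmatropic shifts, and steps 1–5 are replaced.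

**Step 8.**
- Most likely failures: deprotonation of the arylacetaldehyde instead of addition; migration of the O2' silyl group to the new alkoxide before the quench.
- Fallback, from 10 back to 16: chlorite oxidation (NaClO2, NaH2PO4, 2-methylbut-2-ene, t-BuOH/H2O) should give 2-[2-(tert-butyldimethylsilyloxy)-3,4-dimethoxy-5-(2-methylbut-3-en-2-yl)phenyl]acetic acid F7. Amide coupling with N,O-dimethylhydroxylamine hydrochloride (EDCI, HOBt, i-Pr2NEt) gives the N-methoxy-N-methylamide F8. Addition of aryllithium 13 at −78 °C gives ketone 16 directly through the chelated tetrahedral intermediate, so step 9 is not needed.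

**Step 10.**
- Most likely failures: slow transfer at a methylene flanked by two ortho-substituted arenes, which gives the base time to cleave the silyl ether para to the ketone; transfer of the O2' silyl group to the enolate oxygen, followed by closure of the freed phenol onto the ketone.
- Fallback, from 16 back to 17: kinetic deprotonation (LiHMDS, THF, −78 °C) and C-acylation with 2,2,2-trifluoroethyl trifluoroacetate should give 4,4,4-trifluoro-1-[4-(tert-butyldimethylsilyloxy)-2-methoxyphenyl]-2-[2-(tert-butyldimethylsilyloxy)-3,4-dimethoxy-5-(2-methylbut-3-en-2-yl)phenyl]butane-1,3-dione F9. Deacylative diazo transfer with methanesulfonyl azide and Et3N in MeCN at rt then gives 17 with only a weak amine base present.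

## Further compounds

F1 | step 11 | 1-[4-(tert-butyldimethylsilyloxy)-2-hydroxyphenyl]-2-[2-(tert-butyldimethylsilyloxy)-3,4-dimethoxy-5-(2-methylbut-3-en-2-yl)phenyl]ethanone | C=CC(C)(C)c1cc(CC(=O)c2ccc(O[Si](C)(C)C(C)(C)C)cc2O)c(O[Si](C)(C)C(C)(C)C)c(OC)c1OC
F2 | step 11 | 7,2'-bis(tert-butyldimethylsilyloxy)-3',4'-dimethoxy-5'-(2-methylbut-3-en-2-yl)isoflavone | C=CC(C)(C)c1cc(-c2coc3cc(O[Si](C)(C)C(C)(C)C)ccc3c2=O)c(O[Si](C)(C)C(C)(C)C)c(OC)c1OC
F3 | step 11 | (3R,4R)-cis-7,2'-bis(tert-butyldimethylsilyloxy)-3',4'-dimethoxy-5'-(2-methylbut-3-en-2-yl)isoflavan-4-ol | C=CC(C)(C)c1cc([C@@H]2COc3cc(O[Si](C)(C)C(C)(C)C)ccc3[C@@H]2O)c(O[Si](C)(C)C(C)(C)C)c(OC)c1OC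
F4 | step 3 | 5-bromo-2-hydroxy-3,4-dimethoxybenzaldehyde | COc1c(Br)cc(C=O)c(O)c1OC
F5 | step 3 | 5-bromo-2-(tert-butyldimethylsilyloxy)-3,4-dimethoxybenzaldehyde | COc1c(Br)cc(C=O)c(O[Si](C)(C)C(C)(C)C)c1OC
F6 | step 3 | 1-bromo-4-(tert-butyldimethylsilyloxy)-2,3-dimethoxy-5-(2-methoxyethenyl)benzene | COC=Cc1cc(Br)c(OC)c(OC)c1O[Si](C)(C)C(C)(C)C
F7 | step 8 | 2-[2-(tert-butyldimethylsilyloxy)-3,4-dimethoxy-5-(2-methylbut-3-en-2-yl)phenyl]acetic acid | C=CC(C)(C)c1cc(CC(=O)O)c(O[Si](C)(C)C(C)(C)C)c(OC)c1OC
F8 | step 8 | 2-[2-(tert-butyldimethylsilyloxy)-3,4-dimethoxy-5-(2-methylbut-3-en-2-yl)phenyl]-N-methoxy-N-methylacetamide | C=CC(C)(C)c1cc(CC(=O)N(C)OC)c(O[Si](C)(C)C(C)(C)C)c(OC)c1OC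
F9 | step 10 | 4,4,4-trifluoro-1-[4-(tert-butyldimethylsilyloxy)-2-methoxyphenyl]-2-[2-(tert-butyldimethylsilyloxy)-3,4-dimethoxy-5-(2-methylbut-3-en-2-yl)phenyl]butane-1,3-dione | C=CC(C)(C)c1cc(C(C(=O)C(F)(F)F)C(=O)c2ccc(O[Si](C)(C)C(C)(C)C)cc2OC)c(O[Si](C)(C)C(C)(C)C)c(OC)c1OC
A1 | alternative 1 | 2,3-dimethoxy-5-[(3,4-trans)-4-(triethylsilyloxy)-7-(triisopropylsilyloxy)chroman-3-yl]-1,4-benzoquinone | COC1=C(OC)C(=O)C([C@@H]2COc3cc(O[Si](C(C)C)(C(C)C)C(C)C)ccc3[C@H]2O[Si](CC)(CC)CC)=CC1=O
A2 | alternative 2 | (3R)-7-O-(triisopropylsilyl)pervilleanone | C=CC(C)(C)c1cc([C@@H]2COc3cc(O[Si](C(C)C)(C(C)C)C(C)C)ccc3C2=O)c(O)c(OC)c1OC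
A3 | alternative 3 | 7-(triisopropylsilyloxy)-2'-(tert-butyldimethylsilyloxy)-3',4'-dimethoxy-5'-(2-methylbut-3-en-2-yl)isoflavone | C=CC(C)(C)c1cc(-c2coc3cc(O[Si](C(C)C)(C(C)C)C(C)C)ccc3c2=O)c(O[Si](C)(C)C(C)(C)C)c(OC)c1OC
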